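**Plan**

- Locants: furanone O1, C2(=O), C3(CH3), C4(OSO3H), C5; side chain C1′(=CH on C5), C2′(S, CH3), C3′, C4′, C5′=C6′(CH3), C7′, C8′, C9′H2 on C4 of the 2,4-disubstituted furan.
- Cuts, in retrosynthetic order: O–SO3H; furanone C3–C4 (Dieckmann) and C5–O1 (vinylic C–O coupling); C5=C1′ (bromo-HWE); C7′–C8′ (Claisen); furan–CH2–furan and furan–C9′H2CH2.
- Enabling feature: C7′–C8′ is allylic to the trisubstituted C5′=C6′(CH3) alkene, so a temporary CO2H on C8′ makes C5′–C8′ a γ,δ-unsaturated acid, the retron of a [3,3] shift of a C5′–O ester that tethers the two halves; the CO2H is then excised.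
- Forward: bis-furan acid 8 (both furans bought, joined through CH2) and allylic alcohol 14 are esterified, rearranged and decarboxylated; C1′ is raised to the aldehyde, olefinated and acyloxylated; the furanone, the only ring made, is closed by Dieckmann at C3–C4; sulfation is last.
- Stereochemistry: C2′ (S) from (S)-β-citronellene; 5′E from the chair transition state; the 5E ylidene (chain cis to C4) from an E-selective bromo-HWE followed by two geometry-retaining steps.

Key step: step 10

Assumption: the ylidene geometry is taken exactly as written (side chain cis to C4–O, i.e. 5E), and the target is taken as the free hydrogen sulfate, to be released from its pyridinium salt by cold H+ exchange and handled in dilute solution.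

**Route**

Step 1
Reactants: 1 3-bromofuran; 2 4-bromofuran-2-carbaldehyde
Product: 4 (4-bromofuran-2-yl)(furan-3-yl)methanol (racemic), via furan-3-yllithium 3 (not isolated)
Conditions: n-BuLi, THF, −78 °C; then 2, −78 °C; H2O
Reagents that add atoms: none
Why: Br/Li exchange at −78 °C gives positionally stable furan-3-yllithium, whose 1,2-addition to the aldehyde should be much faster than exchange with the C4–Br of 2 (organolithium addition to an aldehyde).

Step 2
Reactants: 4 (4-bromofuran-2-yl)(furan-3-yl)methanol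
Product: 5 4-bromo-2-(furan-3-ylmethyl)furan
Conditions: Et3SiH (excess), TFA, CH2Cl2, −20 → 0 °C, short reaction time
Reagents that add atoms: none
Why: TFA ionises the doubly heteroaryl-stabilised carbinol and Et3SiH captures the cation at the exocyclic carbon (ionic hydrogenation of a diaryl carbinol), run cold and dilute because bis-furylmethanes are acid-sensitive.

Step 3
Reactants: 5 4-bromo-2-(furan-3-ylmethyl)furan; 6 (3-ethoxy-3-oxopropyl)zinc bromide
Product: 7 ethyl 3-[5-(furan-3-ylmethyl)furan-3-yl]propanoate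
Conditions: Pd(OAc)2 (cat.), SPhos (cat.), THF, 60 °C
Reagents that add atoms: none
Why: Negishi sp2–sp3 coupling of a heteroaryl bromide with a primary alkylzinc homoenolate, where the bulky biarylphosphine should outpace β-hydride elimination and the ester is inert to the organozinc.

Step 4
Reactants: 7 ethyl 3-[5-(furan-3-ylmethyl)furan-3-yl]propanoate
Product: 8 3-[5-(furan-3-ylmethyl)furan-3-yl]propanoic acid
Conditions: LiOH, THF/MeOH/H2O, rt; then dilute HCl to pH 3–4, 0 °C
Reagents that add atoms: lithium hydroxide, [Li+].[OH-]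
Why: Ordinary ester saponification, with only a brief cold acidification so that the furans are not exposed to strong acid.

Step 5
Reactants: 9 (S)-β-citronellene [(3S)-3,7-dimethylocta-1,6-diene]
Product: 10 2,2-dimethyl-3-[(3S)-3-methylpent-4-en-1-yl]oxirane (epimer mixture at the oxirane CH)
Conditions: mCPBA (1.0 equiv), CH2Cl2, 0 °C
Reagents that add atoms: mCPBA, OOC(=O)c1cccc(Cl)c1
Why: Prilezhaev epoxidation should select the electron-rich trisubstituted alkene over the vinyl group; the new oxirane stereocentre is uncontrolled and is destroyed in step 10.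

Step 6
Reactants: 10 2,2-dimethyl-3-[(3S)-3-methylpent-4-en-1-yl]oxirane
Product: 12 (2S)-4-(3,3-dimethyloxiran-2-yl)-2-methylbutan-1-ol, via secondary ozonide 11 (not isolated)
Conditions: O3, CH2Cl2, −78 °C; then NaBH4, MeOH, −78 → 0 °C
Reagents that add atoms: ozone, O=[O+][O-]
Why: Ozonolysis of the only remaining alkene with borohydride work-up removes the terminal carbon and gives the primary alcohol directly, so that the α-methyl stereocentre never sits next to a free aldehyde; the epoxide is inert.

Step 7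
Reactants: 12 (2S)-4-(3,3-dimethyloxiran-2-yl)-2-methylbutan-1-ol
Product: 13 tert-butyl{[(2S)-4-(3,3-dimethyloxiran-2-yl)-2-methylbutyl]oxy}dimethylsilane
Conditions: TBSCl, imidazole, CH2Cl2, rt
Reagents that add atoms: TBSCl, CC(C)(C)[Si](C)(C)Cl
Why: Standard silylation of a primary alcohol; the TBS ether should survive the aluminium amide, LDA/TMSCl and radical steps and is removed by fluoride without acid.

Step 8
Reactants: 13 tert-butyl{[(2S)-4-(3,3-dimethyloxiran-2-yl)-2-methylbutyl]oxy}dimethylsilane
Product: 14 (6S)-7-[(tert-butyldimethylsilyl)oxy]-2,6-dimethylhept-1-en-3-ol (epimer mixture at C3)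
Conditions: Et2Al-TMP (from TMPH, n-BuLi, Et2AlCl), toluene, 0 °C → rt; aqueous work-up
Reagents that add atoms: none
Why: Yamamoto-type aluminium amide isomerisation of a trisubstituted epoxide, in which syn β-elimination through a cyclic transition state takes a proton from the less hindered geminal methyl and gives the isopropenyl carbinol; its configuration is irrelevant.

Step 9
Reactants: 8 3-[5-(furan-3-ylmethyl)furan-3-yl]propanoic acid; 14 (6S)-7-[(tert-butyldimethylsilyl)oxy]-2,6-dimethylhept-1-en-3-ol
Product: 15 (6S)-7-[(tert-butyldimethylsilyl)oxy]-2,6-dimethylhept-1-en-3-yl 3-[5-(furan-3-ylmethyl)furan-3-yl]propanoate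
Conditions: DCC, DMAP (cat.), CH2Cl2, 0 °C → rt
Reagents that add atoms: none
Why: Steglich esterification of a secondary allylic alcohol under neutral conditions installs the ester tether that holds the two halves for the rearrangement.

Step 10
Reactants: 15 (6S)-7-[(tert-butyldimethylsilyl)oxy]-2,6-dimethylhept-1-en-3-yl 3-[5-(furan-3-ylmethyl)furan-3-yl]propanoate
Product: 18 (4E,8S)-9-[(tert-butyldimethylsilyl)oxy]-2-{[5-(furan-3-ylmethyl)furan-3-yl]methyl}-4,8-dimethylnon-4-enoic acid (epimer mixture at C2), via silyl ketene acetal 16 (not isolated), via trimethylsilyl ester 17 (not isolated)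
Conditions: LDA, TMSCl–Et3N, THF, −78 °C → rt; then 1 M HCl (aq), 0 °C, brief
Reagents that add atoms: none
Why: Ireland–Claisen rearrangement: LDA/TMSCl at −78 °C converts the ester into silyl ketene acetal 16, which on warming undergoes a concerted [3,3]-sigmatropic shift through a chair transition state that breaks the allylic C5′–O bond and forms the C7′–C8′ σ-bond and the C5′=C6′ alkene, giving silyl ester 17 and, after hydrolysis, acid 18. The closest precedent is the Ireland and Johnson Claisen synthesis of (E)-trisubstituted alkenes from esters of isopropenyl carbinols. No ring is closed, since the six-membered array exists only in the transition state and the ester tether is consumed. The new stereocentre at C8′ (bearing CO2H) is not controlled, because neither ketene acetal geometry nor carbinol configuration is selected, and need not be, as it is erased in step 11; C2′ is remote and untouched. The step must deliver the 5′E alkene, which is secured by the C4′ chain on the carbinol carbon taking the pseudo-equatorial position to avoid the 1,3-diaxial clash with the OSiMe3 group, so that both carbinol epimers converge on the same E alkene. Chemoselective enolisation rests on the pKa gap between the ester α-CH2 and the furan or bis-furyl CH2 hydrogens together with in situ silylation.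

Step 11
Reactants: 18 (4E,8S)-9-[(tert-butyldimethylsilyl)oxy]-2-{[5-(furan-3-ylmethyl)furan-3-yl]methyl}-4,8-dimethylnon-4-enoic acid
Product: 20 tert-butyl{[(2S,5E)-9-[5-(furan-3-ylmethyl)furan-3-yl]-2,6-dimethylnon-5-en-1-yl]oxy}dimethylsilane, via Barton ester 19 (not isolated)
Conditions: N-hydroxypyridine-2-thione, DCC, DMAP (cat.), CH2Cl2, rt, dark; then t-BuSH (excess), hν (tungsten lamp), 10 °C
Reagents that add atoms: none
Why: Barton reductive decarboxylation, in which the thiohydroxamate ester fragments to a secondary alkyl radical that should take hydrogen from the thiol faster than any cyclisation or hydrogen shift open to it, removing the temporary carboxyl and the uncontrolled stereocentre.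

Step 12
Reactants: 20 tert-butyl{[(2S,5E)-9-[5-(furan-3-ylmethyl)furan-3-yl]-2,6-dimethylnon-5-en-1-yl]oxy}dimethylsilane
Product: 21 (2S,5E)-9-[5-(furan-3-ylmethyl)furan-3-yl]-2,6-dimethylnon-5-en-1-ol
Conditions: TBAF, THF, rt
Reagents that add atoms: none
Why: Fluoride cleavage of a primary TBS ether, which needs no acid and leaves furans and alkenes untouched.

Step 13
Reactants: 21 (2S,5E)-9-[5-(furan-3-ylmethyl)furan-3-yl]-2,6-dimethylnon-5-en-1-ol
Product: 22 (2S,5E)-9-[5-(furan-3-ylmethyl)furan-3-yl]-2,6-dimethylnon-5-enal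
Conditions: Dess–Martin periodinane, pyridine, CH2Cl2, 0 °C; used at once
Reagents that add atoms: none
Why: Dess–Martin oxidation under buffered, non-enolising conditions should give the α-methyl aldehyde without epimerisation or attack on the furans.

Step 14
Reactants: 23 methyl 2-[bis(2,2,2-trifluoroethoxy)phosphoryl]acetate
Product: 25 methyl 2-bromo-2-[bis(2,2,2-trifluoroethoxy)phosphoryl]acetate (racemic), via dibromophosphonate 24 (not isolated)
Conditions: Br2, aq NaOH (NaOBr), 0 °C; crude dibromide, then SnCl2·2H2O, EtOH/H2O, 0 °C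
Reagents that add atoms: bromine, BrBr
Why: Exhaustive α-bromination of the active methylene with hypobromite followed by halophilic mono-reduction with tin(II) should give the monobromo phosphonate cleanly, avoiding the mono/di mixtures of direct monobromination.

Step 15
Reactants: 22 (2S,5E)-9-[5-(furan-3-ylmethyl)furan-3-yl]-2,6-dimethylnon-5-enal; 25 methyl 2-bromo-2-[bis(2,2,2-trifluoroethoxy)phosphoryl]acetate
Product: 26 methyl (2E,4S,7E)-2-bromo-11-[5-(furan-3-ylmethyl)furan-3-yl]-4,8-dimethylundeca-2,7-dienoate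
Conditions: t-BuOK, 18-crown-6, THF, −78 °C
Reagents that add atoms: none
Why: Horner–Wadsworth–Emmons olefination with a Still–Gennari-type α-bromophosphonate under dissociating conditions is kinetically controlled and should place the alkyl chain cis to the ester, i.e. the (E)-α-bromoacrylate, while the weakly basic phosphonate anion at −78 °C should not epimerise the aldehyde.

Step 16
Reactants: 26 methyl (2E,4S,7E)-2-bromo-11-[5-(furan-3-ylmethyl)furan-3-yl]-4,8-dimethylundeca-2,7-dienoate; 27 propanoic acid
Product: 28 methyl (2E,4S,7E)-11-[5-(furan-3-ylmethyl)furan-3-yl]-4,8-dimethyl-2-(propanoyloxy)undeca-2,7-dienoate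
Conditions: CuI (cat.), 1,10-phenanthroline (cat.), Cs2CO3, toluene, 90 °C
Reagents that add atoms: none
Why: Copper(I)-catalysed Ullmann-type substitution of an activated alkenyl bromide by a carboxylate (vinylic C–O coupling) should proceed at the sp2 carbon with retention of alkene geometry, so the acyloxy group ends up trans to the chain.

Step 17
Reactants: 28 methyl (2E,4S,7E)-11-[5-(furan-3-ylmethyl)furan-3-yl]-4,8-dimethyl-2-(propanoyloxy)undeca-2,7-dienoate
Product: 29 (5E)-5-{(2S,5E)-9-[5-(furan-3-ylmethyl)furan-3-yl]-2,6-dimethylnon-5-en-1-ylidene}-4-hydroxy-3-methylfuran-2(5H)-one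
Conditions: LiHMDS (2.2 equiv), THF, −78 → −20 °C; cold 0.5 M HCl to pH 3
Reagents that add atoms: none
Why: Dieckmann (intramolecular Claisen) condensation of an α-acyloxy acrylate, in which the propanoate enolate attacks the adjacent methyl ester in a 5-exo-trig closure, formation of the tetronate anion drives the equilibrium, and the enol-ester alkene is not touched, so its E geometry is carried into the 5-ylidene group.

Step 18
Reactants: 29 (5E)-5-{(2S,5E)-9-[5-(furan-3-ylmethyl)furan-3-yl]-2,6-dimethylnon-5-en-1-ylidene}-4-hydroxy-3-methylfuran-2(5H)-one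
Product: 30 (5E)-5-{(2S,5E)-9-[5-(furan-3-ylmethyl)furan-3-yl]-2,6-dimethylnon-5-en-1-ylidene}-3-methyl-2-oxo-2,5-dihydrofuran-4-yl hydrogen sulfate (CNP0018233.1)
Conditions: SO3·pyridine (1.5 equiv), pyridine, 0 °C → rt; then Dowex 50W (H+ form), MeOH/H2O, 0 °C
Reagents that add atoms: sulfur trioxide–pyridine complex, [O-]S(=O)(=O)[n+]1ccccc1
Why: O-Sulfation of the acidic C4 enol with SO3·pyridine, where the tetronate oxygen is far more nucleophilic than the furan carbons, which this reagent sulfonates only on prolonged reaction.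

**Compound list**

1 | 3-bromofuran | Brc1ccoc1 | starting material
2 | 4-bromofuran-2-carbaldehyde | O=Cc1cc(Br)co1 | starting material
3 | furan-3-yllithium | [Li]c1ccoc1 | intermediate (not isolated)
4 | (4-bromofuran-2-yl)(furan-3-yl)methanol, racemic | OC(c1ccoc1)c1cc(Br)co1 | intermediate
5 | 4-bromo-2-(furan-3-ylmethyl)furan | Brc1coc(Cc2ccoc2)c1 | intermediate
6 | (3-ethoxy-3-oxopropyl)zinc bromide | CCOC(=O)CC[Zn]Br | starting material
7 | ethyl 3-[5-(furan-3-ylmethyl)furan-3-yl]propanoate | CCOC(=O)CCc1coc(Cc2ccoc2)c1 | intermediate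
8 | 3-[5-(furan-3-ylmethyl)furan-3-yl]propanoic acid | OC(=O)CCc1coc(Cc2ccoc2)c1 | intermediate
9 | (S)-β-citronellene, (3S)-3,7-dimethylocta-1,6-diene | C=C[C@@H](C)CCC=C(C)C | starting material
10 | 2,2-dimethyl-3-[(3S)-3-methylpent-4-en-1-yl]oxirane, epimer mixture at the oxirane CH | C=C[C@@H](C)CCC1OC1(C)C | intermediate
11 | 3-[(2S)-4-(3,3-dimethyloxiran-2-yl)butan-2-yl]-1,2,4-trioxolane (secondary ozonide) | C1(OCOO1)[C@@H](C)CCC2OC2(C)C | intermediate (not isolated)
12 | (2S)-4-(3,3-dimethyloxiran-2-yl)-2-methylbutan-1-ol | OC[C@@H](C)CCC1OC1(C)C | intermediate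
13 | tert-butyl{[(2S)-4-(3,3-dimethyloxiran-2-yl)-2-methylbutyl]oxy}dimethylsilane | CC(C)(C)[Si](C)(C)OC[C@@H](C)CCC1OC1(C)C | intermediate
14 | (6S)-7-[(tert-butyldimethylsilyl)oxy]-2,6-dimethylhept-1-en-3-ol, epimer mixture at C3 | CC(C)(C)[Si](C)(C)OC[C@@H](C)CCC(O)C(C)=C | intermediate
15 | (6S)-7-[(tert-butyldimethylsilyl)oxy]-2,6-dimethylhept-1-en-3-yl 3-[5-(furan-3-ylmethyl)furan-3-yl]propanoate | CC(C)(C)[Si](C)(C)OC[C@@H](C)CCC(OC(=O)CCc1coc(Cc2ccoc2)c1)C(C)=C | intermediate
16 | trimethylsilyl ketene acetal of 15 | CC(C)(C)[Si](C)(C)OC[C@@H](C)CCC(OC(O[Si](C)(C)C)=CCc1coc(Cc2ccoc2)c1)C(C)=C | intermediate (not isolated)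
17 | trimethylsilyl (4E,8S)-9-[(tert-butyldimethylsilyl)oxy]-2-{[5-(furan-3-ylmethyl)furan-3-yl]methyl}-4,8-dimethylnon-4-enoate | CC(C)(C)[Si](C)(C)OC[C@@H](C)CC/C=C(\C)CC(Cc1coc(Cc2ccoc2)c1)C(=O)O[Si](C)(C)C | intermediate (not isolated)
18 | (4E,8S)-9-[(tert-butyldimethylsilyl)oxy]-2-{[5-(furan-3-ylmethyl)furan-3-yl]methyl}-4,8-dimethylnon-4-enoic acid, epimer mixture at C2 | CC(C)(C)[Si](C)(C)OC[C@@H](C)CC/C=C(\C)CC(Cc1coc(Cc2ccoc2)c1)C(=O)O | intermediate
19 | 2-thioxopyridin-1(2H)-yl ester of 18 (Barton ester) | CC(C)(C)[Si](C)(C)OC[C@@H](C)CC/C=C(\C)CC(Cc1coc(Cc2ccoc2)c1)C(=O)On1ccccc1=S | intermediate (not isolated)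
20 | tert-butyl{[(2S,5E)-9-[5-(furan-3-ylmethyl)furan-3-yl]-2,6-dimethylnon-5-en-1-yl]oxy}dimethylsilane | CC(C)(C)[Si](C)(C)OC[C@@H](C)CC/C=C(\C)CCCc1coc(Cc2ccoc2)c1 | intermediate
21 | (2S,5E)-9-[5-(furan-3-ylmethyl)furan-3-yl]-2,6-dimethylnon-5-en-1-ol | OC[C@@H](C)CC/C=C(\C)CCCc1coc(Cc2ccoc2)c1 | intermediate
22 | (2S,5E)-9-[5-(furan-3-ylmethyl)furan-3-yl]-2,6-dimethylnon-5-enal | O=C[C@@H](C)CC/C=C(\C)CCCc1coc(Cc2ccoc2)c1 | intermediate
23 | methyl 2-[bis(2,2,2-trifluoroethoxy)phosphoryl]acetate | COC(=O)CP(=O)(OCC(F)(F)F)OCC(F)(F)F | starting material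
24 | methyl 2,2-dibromo-2-[bis(2,2,2-trifluoroethoxy)phosphoryl]acetate | COC(=O)C(Br)(Br)P(=O)(OCC(F)(F)F)OCC(F)(F)F | intermediate (not isolated)
25 | methyl 2-bromo-2-[bis(2,2,2-trifluoroethoxy)phosphoryl]acetate, racemic | COC(=O)C(Br)P(=O)(OCC(F)(F)F)OCC(F)(F)F | intermediate
26 | methyl (2E,4S,7E)-2-bromo-11-[5-(furan-3-ylmethyl)furan-3-yl]-4,8-dimethylundeca-2,7-dienoate | COC(=O)/C(Br)=C\[C@@H](C)CC/C=C(\C)CCCc1coc(Cc2ccoc2)c1 | intermediate
27 | propanoic acid | CCC(=O)O | starting material
28 | methyl (2E,4S,7E)-11-[5-(furan-3-ylmethyl)furan-3-yl]-4,8-dimethyl-2-(propanoyloxy)undeca-2,7-dienoate | COC(=O)/C(OC(=O)CC)=C\[C@@H](C)CC/C=C(\C)CCCc1coc(Cc2ccoc2)c1 | intermediate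
29 | (5E)-5-{(2S,5E)-9-[5-(furan-3-ylmethyl)furan-3-yl]-2,6-dimethylnon-5-en-1-ylidene}-4-hydroxy-3-methylfuran-2(5H)-one | CC1=C(O)/C(=C\[C@@H](C)CC/C=C(\C)CCCc2coc(Cc3ccoc3)c2)OC1=O | intermediate
30 | (5E)-5-{(2S,5E)-9-[5-(furan-3-ylmethyl)furan-3-yl]-2,6-dimethylnon-5-en-1-ylidene}-3-methyl-2-oxo-2,5-dihydrofuran-4-yl hydrogen sulfate | CC1=C(OS(=O)(=O)O)/C(=C\[C@@H](C)CC/C=C(\C)CCCc2coc(Cc3ccoc3)c2)OC1=O | target

**Summary**

Total step count: 18. Longest linear sequence: 13 steps (steps 5–13 and 15–18 from (S)-β-citronellene; the bis-furan branch through steps 1–4 is equally long).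

Steps most likely to fail:

Step 16. Oxidative addition of copper to the hindered trisubstituted alkenyl bromide may be slow, and at 90 °C radical or addition–elimination pathways may erode the alkene geometry. The fallback inverts the polarity of the vinyl partner. It sets out from 26: Miyaura borylation (B2pin2, PdCl2(PPh3)2, KOPh, toluene, 50 °C) would give, with retention, methyl (2Z,4S,7E)-11-[5-(furan-3-ylmethyl)furan-3-yl]-4,8-dimethyl-2-(4,4,5,5-tetramethyl-1,3,2-dioxaborolan-2-yl)undeca-2,7-dienoate F1. Treatment with KHF2 would give the corresponding potassium alkenyltrifluoroborate F2. Copper(II)-catalysed oxidative (Chan–Lam-type) coupling of F2 with propanoic acid 27 under O2 at room temperature would then return to the route at 28.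

Step 17. The propanoate enolate may fragment (loss of methylketene with expulsion of the α-keto ester enolate) before it cyclises, closure onto an ester flanked by the cis C2′ branch may be slow, and γ-deprotonation may epimerise C2′. The fallback gives up geometric control in ring formation and corrects the geometry photochemically. It sets out from 22 and needs a methyl tetronate made separately: ethyl 2-methylacetoacetate would be γ-brominated with Br2 to ethyl 4-bromo-2-methyl-3-oxobutanoate F3, cyclised thermally to 4-hydroxy-3-methylfuran-2(5H)-one F4 and O-methylated (Me2SO4, K2CO3) to 4-methoxy-3-methylfuran-2(5H)-one F5. The C5 lithium enolate of F5 (LDA, THF, −78 °C) would add to 22 to give the aldol adduct F6, and mesylation to the mesylate F7 followed by DBU would give mainly the (5Z)-ylidene methyl tetronate F8. Irradiation would set up a Z/E photostationary mixture from which the (5E)-ylidene methyl tetronate F9 would be separated, with F8 recycled. Demethylation by a sulfur nucleophile (LiSPr, HMPA) would return to the route at 29.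

Step 2. Acid-promoted Friedel–Crafts self-condensation of the bis-furyl cation with furan rings may compete with hydride capture. The fallback forms the furan–CH2–furan link by cross-coupling instead of deoxygenation. It sets out from 2 with 6: Negishi coupling (Pd/SPhos), which tolerates the aldehyde, would give ethyl 3-(5-formylfuran-3-yl)propanoate F10. Reduction with NaBH4 would give ethyl 3-[5-(hydroxymethyl)furan-3-yl]propanoate F11, and ClCO2Me/pyridine would give ethyl 3-(5-{[(methoxycarbonyl)oxy]methyl}furan-3-yl)propanoate F12. Palladium-catalysed benzylic-type Suzuki coupling of F12 with furan-3-ylboronic acid (Pd(0)/bisphosphine) would return to the route at 7, bypassing 4 and 5.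

Further compounds
F1 | step 16 | methyl (2Z,4S,7E)-11-[5-(furan-3-ylmethyl)furan-3-yl]-4,8-dimethyl-2-(4,4,5,5-tetramethyl-1,3,2-dioxaborolan-2-yl)undeca-2,7-dienoate | COC(=O)/C(B1OC(C)(C)C(C)(C)O1)=C\[C@@H](C)CC/C=C(\C)CCCc1coc(Cc2ccoc2)c1
F2 | step 16 | potassium trifluoro[(2Z,4S,7E)-11-[5-(furan-3-ylmethyl)furan-3-yl]-1-methoxy-4,8-dimethyl-1-oxoundeca-2,7-dien-2-yl]borate | [K+].COC(=O)/C([B-](F)(F)F)=C\[C@@H](C)CC/C=C(\C)CCCc1coc(Cc2ccoc2)c1
F3 | step 17 | ethyl 4-bromo-2-methyl-3-oxobutanoate | CCOC(=O)C(C)C(=O)CBr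
F4 | step 17 | 4-hydroxy-3-methylfuran-2(5H)-one | CC1=C(O)COC1=O
F5 | step 17 | 4-methoxy-3-methylfuran-2(5H)-one | COC1=C(C)C(=O)OC1
F6 | step 17 | 5-{(2S,5E)-9-[5-(furan-3-ylmethyl)furan-3-yl]-1-hydroxy-2,6-dimethylnon-5-en-1-yl}-4-methoxy-3-methylfuran-2(5H)-one (diastereomer mixture) | COC1=C(C)C(=O)OC1C(O)[C@@H](C)CC/C=C(\C)CCCc1coc(Cc2ccoc2)c1
F7 | step 17 | methanesulfonate of F6 | COC1=C(C)C(=O)OC1C(OS(C)(=O)=O)[C@@H](C)CC/C=C(\C)CCCc1coc(Cc2ccoc2)c1
F8 | step 17 | (5Z)-5-{(2S,5E)-9-[5-(furan-3-ylmethyl)furan-3-yl]-2,6-dimethylnon-5-en-1-ylidene}-4-methoxy-3-methylfuran-2(5H)-one | COC1=C(C)C(=O)O/C1=C\[C@@H](C)CC/C=C(\C)CCCc1coc(Cc2ccoc2)c1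
F9 | step 17 | (5E)-5-{(2S,5E)-9-[5-(furan-3-ylmethyl)furan-3-yl]-2,6-dimethylnon-5-en-1-ylidene}-4-methoxy-3-methylfuran-2(5H)-one | COC1=C(C)C(=O)O/C1=C/[C@@H](C)CC/C=C(\C)CCCc1coc(Cc2ccoc2)c1
F10 | step 2 | ethyl 3-(5-formylfuran-3-yl)propanoate | CCOC(=O)CCc1coc(C=O)c1
F11 | step 2 | ethyl 3-[5-(hydroxymethyl)furan-3-yl]propanoate | CCOC(=O)CCc1coc(CO)c1
F12 | step 2 | ethyl 3-(5-{[(methoxycarbonyl)oxy]methyl}furan-3-yl)propanoate | CCOC(=O)CCc1coc(COC(=O)OC)c1
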